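**Plan**
- Retrosynthetic cuts, in order: the C8 methacrylate and C10 acetate C–O bonds; the C1–C10 bond of the ten-membered ring; C8–C9; C13–O with C11–H; and C6–C7 together with the lactone C12–O6 bond.
- Forward: nerol gives the C1–C6 epoxy aldehyde; a 2-(methoxycarbonyl)allylboronate adds and lactonises to the cis γ-lactone (C6, C7). Conjugate borylation/oxidation brings in C13–O and C11; allylation and Wacker oxidation add C9, C10 and C14; ozonolysis frees C1. The ten-membered carbocycle is closed last, followed by two acylations.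
- Stereochemistry: C4/C5 by Sharpless epoxidation; C6 by Felkin–Anh addition; C7 by the closed allylboration transition state; C11 by convex-face protonation; C8 by the chiral allylborane; C10 by a chiral triazolylidene.
- Enabling feature: the C1(=O)–C10(O) α-ketol is the retron of acyl-anion addition of a C1 aldehyde to a C10 methyl ketone. The cis γ-lactone (C5 and C8 arms cis on C6/C7) and the cis oxirane (C3 and C6 cis on C4/C5) fold the two arms toward each other.

Key step: step 15

Assumption: locants follow a germacranolide-type numbering (C1 ketone, C4/C5 oxirane, C6 lactone carbinol, C7 ring-fusion CH, C8 methacrylate carbinol, C10 tertiary acetate carbon, C11/C12/C13 lactone α-carbon, carbonyl and acetoxymethyl carbon); the allylborane of step 11 and the triazolium salt of step 15 are taken as purchasable.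

**Step 1**
Reactants: 1 nerol, (2Z)-3,7-dimethylocta-2,6-dien-1-ol
Product: 2 (2S,3R)-2,3-epoxynerol, [(2S,3R)-3-methyl-3-(4-methylpent-3-en-1-yl)oxiran-2-yl]methanol
Conditions: Ti(OiPr)4 (10 mol %), L-(+)-diethyl tartrate (12 mol %), tBuOOH, 4 Å MS, CH2Cl2, −20 °C
Reagents that add atoms: tert-butyl hydroperoxide, CC(C)(C)OO
Why: Sharpless asymmetric epoxidation of the Z allylic alcohol, in which the L-(+)-tartrate titanium complex delivers oxygen to one face of the C4=C5 bond only (the remote alkene has no directing hydroxyl), setting C4 (R) and C5 (S) and, from the Z geometry, the cis relationship of C3 and C6 on the oxirane.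

**Step 2**
Reactants: 2 (2S,3R)-2,3-epoxynerol
Product: 3 (2R,3R)-3-methyl-3-(4-methylpent-3-en-1-yl)oxirane-2-carbaldehyde
Conditions: Dess–Martin periodinane, NaHCO3, CH2Cl2, 0 °C, used crude
Reagents that add atoms: none
Why: Dess–Martin oxidation of the primary epoxy alcohol under buffered conditions should give the epoxy aldehyde without epimerisation at C5 and creates no new stereocentre.

**Step 3**
Reactants: 4 (tert-butyldimethylsilyloxy)acetaldehyde; 5 methyl acrylate
Product: 6 methyl 4-[(tert-butyldimethylsilyl)oxy]-3-hydroxy-2-methylidenebutanoate (racemic)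
Conditions: 1,4-diazabicyclo[2.2.2]octane (0.5 equiv), excess 5, rt
Reagents that add atoms: none
Why: Morita–Baylis–Hillman reaction of the reactive α-silyloxy aldehyde with the acrylate; the carbinol centre forms racemic and is erased in step 5.

**Step 4**
Reactants: 6 Morita–Baylis–Hillman alcohol
Product: 7 methyl 3-acetoxy-4-[(tert-butyldimethylsilyl)oxy]-2-methylidenebutanoate (racemic)
Conditions: Ac2O, pyridine, 4-(dimethylamino)pyridine (5 mol %), CH2Cl2, 0 °C
Reagents that add atoms: acetic anhydride, CC(=O)OC(C)=O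
Why: Acyl-pyridinium-mediated acetylation turns the allylic hydroxyl into the leaving group for the SN2′ substitution that follows.

**Step 5**
Reactants: 7 allylic acetate
Product: 8 methyl (2E)-4-[(tert-butyldimethylsilyl)oxy]-2-[(4,4,5,5-tetramethyl-1,3,2-dioxaborolan-2-yl)methyl]but-2-enoate (CH2OTBS cis to CH2B)
Conditions: B2pin2, CuCl (10 mol %), KOAc, DMF, rt
Reagents that add atoms: bis(pinacolato)diboron, CC1(C)OB(OC1(C)C)B1OC(C)(C)C(C)(C)O1
Why: Copper-catalysed allylic borylation (Hosomi–Miyaura type SN2′: boryl-copper addition to the acrylate CH2, then β-acetoxy elimination) should give the trisubstituted 2-(methoxycarbonyl)allylboronate with the CH2OTBS group trans to the ester, the geometry needed for syn allyl transfer.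

**Step 6**
Reactants: 3 epoxy aldehyde; 8 allylboronate
Product: 10 (4S,5S)-4-{[(tert-butyldimethylsilyl)oxy]methyl}-3-methylidene-5-[(2S,3R)-3-methyl-3-(4-methylpent-3-en-1-yl)oxiran-2-yl]oxolan-2-one (cis lactone; target locants 4R,5S,6S,7S), via syn-homoallylic pinacol borate 9 (not isolated)
Conditions: toluene, 4 Å MS, 70 °C, sealed tube
Reagents that add atoms: none
Why: Thermal 2-(alkoxycarbonyl)allylboration through a Zimmerman–Traxler chair followed by lactonisation of the borate onto the methyl ester: the γ-substituent cis to CH2B sits axial and gives the syn adduct, hence the cis lactone (C7 relative to C6), while C6 is set by Felkin–Anh/Cornforth attack anti to the oxirane C–O bond of the cis-substituted epoxy aldehyde (5,6-erythro).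

**Step 7**
Reactants: 10 α-methylene lactone
Product: 12 (3R,4S,5S)-4-{[(tert-butyldimethylsilyl)oxy]methyl}-3-(hydroxymethyl)-5-[(2S,3R)-3-methyl-3-(4-methylpent-3-en-1-yl)oxiran-2-yl]oxolan-2-one, via C13-pinacolboryl lactone 11 (not isolated)
Conditions: B2pin2 (1.1 equiv), CuCl (5 mol %), 4,5-bis(diphenylphosphino)-9,9-dimethylxanthene (5 mol %), NaOtBu (10 mol %), MeOH (2 equiv), THF, 0 °C; then NaBO3·4H2O, THF/H2O, 0 °C → rt
Reagents that add atoms: bis(pinacolato)diboron, CC1(C)OB(OC1(C)C)B1OC(C)(C)C(C)(C)O1 (boron of 11); sodium perborate, [Na+].[Na+].O[B-]1(O)OO[B-](O)(O)OO1 (hydroxyl oxygen of 12)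
Why: Copper-catalysed conjugate borylation of the enoate, with methanol protonating the copper enolate on the lactone face opposite the cis C5 and C8 appendages, should set C11 with C13 cis to both, and stereoretentive perborate oxidation of the C–B bond then gives the primary alcohol while isolated alkenes and the oxirane stay untouched.

**Step 8**
Reactants: 12 C13 alcohol
Product: 13 [(3R,4S,5S)-4-{[(tert-butyldimethylsilyl)oxy]methyl}-5-[(2S,3R)-3-methyl-3-(4-methylpent-3-en-1-yl)oxiran-2-yl]-2-oxooxolan-3-yl]methyl acetate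
Conditions: Ac2O, pyridine, 4-(dimethylamino)pyridine (5 mol %), CH2Cl2, 0 °C
Reagents that add atoms: acetic anhydride, CC(=O)OC(C)=O
Why: Acetylation of the primary alcohol installs the C13 acetate of the target under conditions too weakly basic for β-elimination or C11 epimerisation.

**Step 9**
Reactants: 13 silyl ether
Product: 14 [(3R,4S,5S)-4-(hydroxymethyl)-5-[(2S,3R)-3-methyl-3-(4-methylpent-3-en-1-yl)oxiran-2-yl]-2-oxooxolan-3-yl]methyl acetate
Conditions: HF·pyridine, pyridine, THF, 0 °C
Reagents that add atoms: none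
Why: Buffered fluoride desilylation removes the primary TBS ether while acetate, lactone and oxirane persist; the short, cold, non-basic treatment is meant to forestall acetyl migration or translactonisation to the freed hydroxyl.

**Step 10**
Reactants: 14 primary alcohol
Product: 15 [(3R,4R,5S)-4-formyl-5-[(2S,3R)-3-methyl-3-(4-methylpent-3-en-1-yl)oxiran-2-yl]-2-oxooxolan-3-yl]methyl acetate
Conditions: Dess–Martin periodinane, NaHCO3, CH2Cl2, 0 °C, used crude
Reagents that add atoms: none
Why: Dess–Martin oxidation under neutral buffered conditions gives the C8 aldehyde, which is used at once because C7–H is α to it and the lactone oxygen is β.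

**Step 11**
Reactants: 15 aldehyde
Product: 17 [(3R,4S,5S)-4-[(1S)-1-hydroxybut-3-en-1-yl]-5-[(2S,3R)-3-methyl-3-(4-methylpent-3-en-1-yl)oxiran-2-yl]-2-oxooxolan-3-yl]methyl acetate, via diisopinocampheylborinate 16 (not isolated)
Conditions: (−)-Ipc2B(allyl) (from (+)-α-pinene, 1 M in pentane), Et2O, −78 °C; then NaBO3·4H2O, THF/H2O, 0 °C
Reagents that add atoms: (−)-B-allyldiisopinocampheylborane, C=CCB([C@@H]1C[C@@H]2C[C@H]([C@H]1C)C2(C)C)[C@@H]1C[C@@H]2C[C@H]([C@H]1C)C2(C)C
Why: Brown asymmetric allylboration, in which the (+)-α-pinene-derived borane transfers allyl to the Si face of the aldehyde through a chair transition state under reagent control, should set C8 (S) irrespective of the α-stereocentre, and the mild perborate work-up cleaves the borinate.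

**Step 12**
Reactants: 17 homoallylic alcohol
Product: 18 [(3R,4R,5S)-4-[(1S)-1-[(tert-butyldimethylsilyl)oxy]but-3-en-1-yl]-5-[(2S,3R)-3-methyl-3-(4-methylpent-3-en-1-yl)oxiran-2-yl]-2-oxooxolan-3-yl]methyl acetate
Conditions: TBSOTf, 2,6-lutidine, CH2Cl2, −78 °C
Reagents that add atoms: tert-butyldimethylsilyl trifluoromethanesulfonate, CC(C)(C)[Si](C)(C)OS(=O)(=O)C(F)(F)F
Why: Silylation of the hindered secondary hydroxyl blocks translactonisation onto O8 and later β-elimination next to the C10 ketone.

**Step 13**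
Reactants: 18 terminal alkene
Product: 19 [(3R,4R,5S)-4-[(1S)-1-[(tert-butyldimethylsilyl)oxy]-3-oxobutyl]-5-[(2S,3R)-3-methyl-3-(4-methylpent-3-en-1-yl)oxiran-2-yl]-2-oxooxolan-3-yl]methyl acetate
Conditions: PdCl2 (10 mol %), CuCl (1 equiv), O2 (1 atm), DMF/H2O 7:1, rt
Reagents that add atoms: water, O
Why: Tsuji–Wacker oxidation (Markovnikov hydroxypalladation of the monosubstituted alkene, then β-hydride elimination) should give the C10 methyl ketone while the trisubstituted alkene does not react.

**Step 14**
Reactants: 19 methyl ketone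
Product: 21 [(3R,4R,5S)-4-[(1S)-1-[(tert-butyldimethylsilyl)oxy]-3-oxobutyl]-5-[(2S,3R)-3-methyl-3-(3-oxopropyl)oxiran-2-yl]-2-oxooxolan-3-yl]methyl acetate (keto aldehyde), via secondary ozonide 20 (not isolated)
Conditions: O3, CH2Cl2, −78 °C; then PPh3, −78 °C → rt
Reagents that add atoms: ozone, [O-][O+]=O
Why: Ozonolysis of the only remaining alkene ([3+2] cycloaddition, cycloreversion and recombination to the ozonide, reduced by the phosphine) unveils the C1 aldehyde and releases acetone.

**Step 15**
Reactants: 21 keto aldehyde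
Product: 23 ten-membered α-ketol (C1 ketone, C10 tertiary alcohol, C8 OTBS, C13 OAc; 4R,5S,6S,7R,8S,10R,11R), via Breslow enaminol 22 (not isolated)
Conditions: cis-2-(pentafluorophenyl)-5a,10b-dihydro-4H,6H-indeno[2,1-b][1,2,4]triazolo[4,3-d][1,4]oxazin-2-ium tetrafluoroborate (20 mol %, enantiomer chosen for the 10R ketol), iPr2NEt (20 mol %), toluene, 40 °C, slow addition of 21 to 2 mM
Reagents that add atoms: none
Why: Proposed new method: the triazolylidene adds to the C1 aldehyde and a proton shift gives Breslow intermediate 22, an acyl-anion equivalent that adds to the C10 methyl ketone and then releases the carbene, so the C1–C10 bond, the C1 ketone and the C10 tertiary carbinol arise in one redox-neutral event from a linear keto aldehyde. The closest known reaction type is the intramolecular crossed aldehyde–ketone benzoin reaction, established for five- and six-membered α-ketols with chiral aminoindanol triazolium salts, together with macrocyclic acyl-anion (Stetter, acyloin) closures; a ten-membered carbocycle has not been closed this way. The ring closes in a 10-exo-trig mode, helped by the cis-fused γ-lactone (C5 and C8 arms cis on C6/C7) and the cis C4–C5 oxirane, which turn the arms toward each other, and by the reversibility of aldehyde homo-benzoin oligomers, which high dilution should funnel into the ring. C10 is created by attack on the Si face of the ketone, selected by the chiral triazolylidene in its hydrogen-bonded transition state acting with the C8 silyloxy centre β to the ketone; which antipode of the salt matches the substrate cannot be assigned in advance, and both are at hand. The step needs chemoselectivity (only the aldehyde can form a Breslow intermediate, and the saturated lactone offers no Stetter acceptor) and freedom from base damage (catalytic tertiary amine only, so the β-silyloxy ketone and the β-acetoxy lactone should not eliminate).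

**Step 16**
Reactants: 23 α-ketol
Product: 24 C10 acetate of the ten-membered ketone (C8 OTBS; 4R,5S,6S,7R,8S,10R,11R)
Conditions: Ac2O, 4-(dimethylamino)pyridine (1.5 equiv), CH2Cl2, rt → 35 °C
Reagents that add atoms: acetic anhydride, CC(=O)OC(C)=O
Why: Acyl-pyridinium acetylation of the tertiary α-ketol hydroxyl avoids strong base and Lewis acid, so α-ketol rearrangement and oxirane opening should not compete, and C10 is untouched.

**Step 17**
Reactants: 24 silyl ether
Product: 25 C8 alcohol (4R,5S,6S,7S,8S,10R,11R)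
Conditions: HF·pyridine, pyridine, THF, 0 °C → rt
Reagents that add atoms: none
Why: Buffered fluoride desilylation frees the C8 hydroxyl without touching the two acetates, the α-acetoxy ketone, the lactone or the oxirane.

**Step 18**
Reactants: 25 C8 alcohol
Product: 26 CNP0166747.1 (4R,5S,6S,7S,8S,10R,11R)
Conditions: methacrylic anhydride, Et3N, 4-(dimethylamino)pyridine (10 mol %), CH2Cl2, 0 °C
Reagents that add atoms: methacrylic anhydride, C=C(C)C(=O)OC(=O)C(C)=C
Why: Acyl-pyridinium-mediated esterification with retention at C8, run cold and directly after step 17 so that the cis γ-hydroxy lactone has no time to translactonise.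

**Compound list**
1 | nerol, (2Z)-3,7-dimethylocta-2,6-dien-1-ol | CC(C)=CCC/C(C)=C\CO | starting material
2 | (2S,3R)-2,3-epoxynerol | CC(C)=CCC[C@@]1(C)O[C@H]1CO | intermediate
3 | (2R,3R)-3-methyl-3-(4-methylpent-3-en-1-yl)oxirane-2-carbaldehyde | CC(C)=CCC[C@@]1(C)O[C@H]1C=O | intermediate
4 | (tert-butyldimethylsilyloxy)acetaldehyde | CC(C)(C)[Si](C)(C)OCC=O | starting material
5 | methyl acrylate | C=CC(=O)OC | starting material
6 | methyl 4-[(tert-butyldimethylsilyl)oxy]-3-hydroxy-2-methylidenebutanoate (racemic) | C=C(C(=O)OC)C(O)CO[Si](C)(C)C(C)(C)C | intermediate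
7 | methyl 3-acetoxy-4-[(tert-butyldimethylsilyl)oxy]-2-methylidenebutanoate (racemic) | C=C(C(=O)OC)C(OC(C)=O)CO[Si](C)(C)C(C)(C)C | intermediate
8 | methyl (2E)-4-[(tert-butyldimethylsilyl)oxy]-2-[(4,4,5,5-tetramethyl-1,3,2-dioxaborolan-2-yl)methyl]but-2-enoate | CC(C)(C)[Si](C)(C)OC/C=C(\CB1OC(C)(C)C(C)(C)O1)C(=O)OC | intermediate
9 | pinacol borate of the syn homoallylic alcohol (C6–O–B; 4R,5S,6S,7S), methyl ester | CC(C)(C)[Si](C)(C)OC[C@@H]([C@H](OB1OC(C)(C)C(C)(C)O1)[C@@H]2O[C@]2(C)CCC=C(C)C)C(=C)C(=O)OC | intermediate (not isolated)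
10 | cis α-methylene γ-lactone with C7 CH2OTBS (4R,5S,6S,7S) | CC(C)(C)[Si](C)(C)OC[C@@H]1C(=C)C(=O)O[C@@H]1[C@@H]2O[C@]2(C)CCC=C(C)C | intermediate
11 | C13-pinacolboryl lactone (4R,5S,6S,7S,11S) | CC(C)(C)[Si](C)(C)OC[C@@H]1[C@H](CB3OC(C)(C)C(C)(C)O3)C(=O)O[C@@H]1[C@@H]2O[C@]2(C)CCC=C(C)C | intermediate (not isolated)
12 | C13 alcohol, all-cis lactone (4R,5S,6S,7S,11R) | CC(C)(C)[Si](C)(C)OC[C@@H]1[C@H](CO)C(=O)O[C@@H]1[C@@H]2O[C@]2(C)CCC=C(C)C | intermediate
13 | C13 acetate, C8 OTBS (4R,5S,6S,7S,11R) | CC(C)(C)[Si](C)(C)OC[C@@H]1[C@H](COC(C)=O)C(=O)O[C@@H]1[C@@H]2O[C@]2(C)CCC=C(C)C | intermediate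
14 | C8 primary alcohol (4R,5S,6S,7S,11R) | OC[C@@H]1[C@H](COC(C)=O)C(=O)O[C@@H]1[C@@H]2O[C@]2(C)CCC=C(C)C | intermediate
15 | C8 aldehyde (4R,5S,6S,7R,11R) | O=C[C@@H]1[C@H](COC(C)=O)C(=O)O[C@@H]1[C@@H]2O[C@]2(C)CCC=C(C)C | intermediate
16 | diisopinocampheylborinate of 17 | C=CC[C@H](OB([C@@H]3C[C@@H]4C[C@H]([C@H]3C)C4(C)C)[C@@H]3C[C@@H]4C[C@H]([C@H]3C)C4(C)C)[C@@H]1[C@H](COC(C)=O)C(=O)O[C@@H]1[C@@H]2O[C@]2(C)CCC=C(C)C | intermediate (not isolated)
17 | C8 homoallylic alcohol (4R,5S,6S,7S,8S,11R) | C=CC[C@H](O)[C@@H]1[C@H](COC(C)=O)C(=O)O[C@@H]1[C@@H]2O[C@]2(C)CCC=C(C)C | intermediate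
18 | C8 TBS ether, terminal alkene (4R,5S,6S,7R,8S,11R) | C=CC[C@H](O[Si](C)(C)C(C)(C)C)[C@@H]1[C@H](COC(C)=O)C(=O)O[C@@H]1[C@@H]2O[C@]2(C)CCC=C(C)C | intermediate
19 | C10 methyl ketone (4R,5S,6S,7R,8S,11R) | CC(=O)C[C@H](O[Si](C)(C)C(C)(C)C)[C@@H]1[C@H](COC(C)=O)C(=O)O[C@@H]1[C@@H]2O[C@]2(C)CCC=C(C)C | intermediate
20 | secondary ozonide of 19 (3,3-dimethyl-1,2,4-trioxolane at C1) | CC(=O)C[C@H](O[Si](C)(C)C(C)(C)C)[C@@H]1[C@H](COC(C)=O)C(=O)O[C@@H]1[C@@H]2O[C@]2(C)CCC3OOC(C)(C)O3 | intermediate (not isolated)
21 | keto aldehyde (C1 CHO, C10 methyl ketone; 4R,5S,6S,7R,8S,11R) | CC(=O)C[C@H](O[Si](C)(C)C(C)(C)C)[C@@H]1[C@H](COC(C)=O)C(=O)O[C@@H]1[C@@H]2O[C@]2(C)CCC=O | intermediate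
22 | Breslow enaminol of 21 with the triazolylidene (catalyst stereocentres left unspecified in the SMILES) | CC(=O)C[C@H](O[Si](C)(C)C(C)(C)C)[C@@H]1[C@H](COC(C)=O)C(=O)O[C@@H]1[C@@H]2O[C@]2(C)CCC(O)=C3N(c4c(F)c(F)c(F)c(F)c4F)N=C5COC6Cc7ccccc7C6N35 | intermediate (not isolated)
23 | ten-membered α-ketol (C10 OH, C8 OTBS; 4R,5S,6S,7R,8S,10R,11R) | CC(C)(C)[Si](C)(C)O[C@H]1C[C@@](C)(O)C(=O)CC[C@@]2(C)O[C@H]2[C@H]2OC(=O)[C@@H](COC(C)=O)[C@H]21 | intermediate
24 | C10 acetate, C8 OTBS (4R,5S,6S,7R,8S,10R,11R) | CC(C)(C)[Si](C)(C)O[C@H]1C[C@@](C)(OC(C)=O)C(=O)CC[C@@]2(C)O[C@H]2[C@H]2OC(=O)[C@@H](COC(C)=O)[C@H]21 | intermediate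
25 | C8 alcohol (4R,5S,6S,7S,8S,10R,11R) | O[C@H]1C[C@@](C)(OC(C)=O)C(=O)CC[C@@]2(C)O[C@H]2[C@H]2OC(=O)[C@@H](COC(C)=O)[C@H]21 | intermediate
26 | CNP0166747.1 (4R,5S,6S,7S,8S,10R,11R) | C=C(C)C(=O)O[C@H]1C[C@@](C)(OC(C)=O)C(=O)CC[C@@]2(C)O[C@H]2[C@H]2OC(=O)[C@@H](COC(C)=O)[C@H]21 | target

**Step count**
Total: 18 steps. Longest linear sequence: 16 steps (steps 3–18, from 4 and 5); the nerol branch (steps 1–2) joins at step 6.

**Steps most likely to fail**

Step 15 (carbene-catalysed ring closure). The closure may lose to intermolecular aldehyde homo-coupling and oligomerisation, or the catalyst may not turn over on the hindered ketone. In that case the ring would be closed reductively from 21. Slow addition of 21 to SmI2 in THF (−78 °C → rt, high dilution) effects a pinacol macrocyclisation through the aldehyde ketyl, a known route to medium-ring 1,2-diols, and gives the macrocyclic 1,10-diol F1. Its secondary C1 hydroxyl is then oxidised selectively with Dess–Martin periodinane/NaHCO3 (the tertiary C10 hydroxyl cannot react), which returns to ketol 23. C10 epimers would be separated at the diol or ketol stage.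

Step 6 (allylboration of the epoxy aldehyde). The epoxy aldehyde may decompose during prolonged heating, or facial selectivity at C6 may be poor. The C6–C7 bond would then be made by a room-temperature Barbier-type reaction of an organochromium species generated in situ, in place of the thermal transfer from an isolated boronate. Alcohol 6 is converted with N-bromosuccinimide/Me2S (allylic transposition) into methyl (2Z)-2-(bromomethyl)-4-[(tert-butyldimethylsilyl)oxy]but-2-enoate F2. CrCl2 in THF (0 °C → rt; Nozaki–Hiyama-type 2-(alkoxycarbonyl)allylation, known to favour cis β,γ-disubstituted α-methylene lactones) couples F2 with aldehyde 3 to the syn hydroxy ester F3, which lactonises on work-up and rejoins the route at 10.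

Step 11 (allylation of aldehyde 15). The aldehyde may epimerise at C7 or lose the lactone oxygen by β-elimination during allylboration and oxidative work-up; the later Wacker oxidation may also be regiochemically unclean. The C9–C10–C14 unit would then be added as acetone in a single aldol step. The diisopinocampheylboron enolate of acetone (Ipc2BCl antipode that attacks the Si face of C8, Et3N, Et2O, −78 °C) adds to 15 and gives β-hydroxy ketone F4 directly. Silylation (TBSOTf, 2,6-lutidine) rejoins the route at 19, bypassing 17 and 18.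

**Further compounds**
F1 | step 15 | macrocyclic 1,10-diol (C1 secondary and C10 tertiary hydroxyls, C8 OTBS, C13 OAc; C1 configuration open) | CC(C)(C)[Si](C)(C)O[C@H]1C[C@@](C)(O)C(O)CC[C@@]2(C)O[C@H]2[C@H]2OC(=O)[C@@H](COC(C)=O)[C@H]21
F2 | step 6 | methyl (2Z)-2-(bromomethyl)-4-[(tert-butyldimethylsilyl)oxy]but-2-enoate | CC(C)(C)[Si](C)(C)OC/C=C(\CBr)C(=O)OC
F3 | step 6 | syn hydroxy ester (C6 OH, methyl ester; 4R,5S,6S,7S) | CC(C)(C)[Si](C)(C)OC[C@@H]([C@H](O)[C@@H]1O[C@]1(C)CCC=C(C)C)C(=C)C(=O)OC
F4 | step 11 | β-hydroxy ketone (C8 OH, C10 methyl ketone; 4R,5S,6S,7S,8S,11R) | CC(=O)C[C@H](O)[C@@H]1[C@H](COC(C)=O)C(=O)O[C@@H]1[C@@H]2O[C@]2(C)CCC=C(C)C
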